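The runs were computed with constants of no real substance, noise included.

The ratio of single product read to solid substrate lost in the east run is 0.0294 at 80.0 s, with a scatter of 0.5 percentage points on each reading, so the falling solid is the trace to reckon from. Its early slope, a reading that carries this scatter, gives the dissolving time τ, the time in which the early pace clears the whole charge, 13.1 min.

| setting | east | flask |
|---|---|---|
| solid substrate | 0.50 M | 0.50 M |
| partner | 0.55 M | 0.550 M |
| remark | the very flask that is asked about, followed so far |  |
| time |  | 8.0 min |

east run (percent of the solid substrate charged)

| time / s | solid substrate / % | single product / % |
|---|---|---|
| 10.0 | 98.9 | 0.7 |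
| 15.0 | 98.4 | 0.3 |
| 40.0 | 94.7 | 0 |
| 80.0 | 89.8 | 0.3 |

(standard deviation of a reading: 0.5 percentage points)

- amount of solid substrate at 8.0 min, in percent of the solid substrate charged (only what is still solid)
- amount of single product at 8.0 min, in percent of the solid substrate charged
- amount of bis adduct at 8.0 min, in percent of the solid substrate charged

- what was read earlier has a scatter of 0.5 percentage points, one standard deviation
- at the start none of the solid substrate is in solution
- a reading or a percentage of single product counts all its forms, free or not

The east run and the asked flask share their charges and differ in time of reading: the east run stops at t/τ = 0.102, where its readings still lie near a straight zero-order line, whereas the asked flask stands at t/τ = 0.612, far beyond them, so the readings do not test that line at the asked time. The reckoning offered here, which assumes a pace proportional to the solid present, first takes the line and leaves 38.8% solid. Going round once more with the mean of the start and that answer, 69.4%, as the acting share, it leaves 57.5%; it gives no figure for single product or bis adduct.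

The forecast gives 47% solid substrate, 4% single product and 38% bis adduct, leaning “toward fast follow-on reaction”, and it keeps less solid than this reckoning.

The flask gives 57.8% solid substrate, 9.69% single product and 0.194% bis adduct.

    starting material + single product ⇌ idle adduct, settled at all times (K = 6.00 M⁻¹)
    starting material + partner → single product (k = 0.00210 M⁻¹ s⁻¹)
    partner + single product → bis adduct (k = 3.50 × 10⁻⁴ M⁻¹ s⁻¹)
    crystals ⇌ single product, rate k4*(cs4 - [single product]) while solid is left; crystals form when [single product] > cs4 (solubility = 0.230 M, k = 0.200 s⁻¹)
    solid substrate ⇌ starting material, rate k5*(cs5 - [starting material]) while solid is left; crystals form when [starting material] > cs5 (solubility = 0.240 M, k = 0.00300 s⁻¹)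

In the flask, solid substrate went into solution throughout, reaching the midpoint of its turnover up to 8.0 min at 3.11 min with 27.9% of starting material in solution at the end, while the passing of starting material and partner into single product reached its midpoint later, at 5.05 min, and the half-life of free dissolved single product by the follow-on to bis adduct stood at 61 min at 3.11 min, long against 8.0 min. The scheme's dissolving pace follows the gap between 0.24 M and starting material rather than the solid left, so the acting share 69.4% is a stand-in, and the flask's own share, solid lost over t/τ, reads 69.0%; for the same charge read at 3.0 min, t/τ = 0.229, the two rounds leave 79.7%, and that flask holds 79.5%.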